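## Retrosynthetic overview

1. Feature: the core is numbered as benzo[7]annulen-5-one (benzenoid C1–C4, fusion C4a/C9a, C5=O, C6–OH, C7, C8, C9). The galloylated chroman G sits on C1 and chroman F on C8. The seven-membered ring holds a two-carbon unit C7–C8 between C6 and C9. Taken out with chroman F, this unit is a terminal alkyne, and what remains is a 2-oxygenated inden-1-one.
2. Target ⇒ (debenzylation, O6 deprotection) protected benzotropolone ⇒ (re-join C6–C9) cis-fused cyclobuta[a]indenone ⇒ (cut C6–C7 and C8–C9) 2-siloxyindenone carrying chroman G + cis-2-ethynylchroman.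
3. Siloxyindenone ⇒ 1,2-diketone ⇒ indanone gallate ⇒ 4-bromoindanone. Chroman G is built by Stille alkenylation, asymmetric epoxidation, phenoxide opening (inversion at C2), an inverting epoxide transposition (inversion at C3) and arene–epoxide closure.
4. Ethynylchroman ⇒ kinetic-resolution epoxidation of an alkynyl vinyl carbinol, Mitsunobu etherification (inversion), then the same kind of arene–epoxide closure.
5. Ring order: five-membered ring, pyran of G (pyran of F in parallel), cyclobutene, seven-membered ring.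

Key step: step 22

Assumption: the SMILES is taken as binding (galloyl on the chroman at benzenoid C1). O6 is carried as a tert-butyldimethylsilyl ether rather than a benzyl ether because it goes on by enol silylation, shields C6, offers no activated hydrogen to the excited carbonyl, and can be removed on its own.

## Route

Step 1
Reactants: 1 phloroglucinol
Product: 2 3,5-bis(benzyloxy)phenol
Conditions: BnBr (2.0 equiv), K2CO3, DMF, 0 °C to rt; chromatography
Reagents that add atoms: benzyl bromide, BrCc1ccccc1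
Why: Williamson etherification with two equivalents of halide makes the diether the main member of a statistical set, from which it is separated by chromatography.

Step 2
Reactants: 3 trimethylsilylacetylene; 4 acrolein
Product: 6 rac-5-(trimethylsilyl)pent-1-en-4-yn-3-ol, via lithium trimethylsilylacetylide 5 (not isolated)
Conditions: n-BuLi, THF, −78 °C; then 4; H2O
Reagents that add atoms: none
Why: The hard lithium acetylide adds 1,2 to the enal (carbonyl addition), and the racemic carbinol is resolved in step 3.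

Step 3
Reactants: 6 rac-5-(trimethylsilyl)pent-1-en-4-yn-3-ol
Product: 7 (1S)-1-[(2R)-oxiran-2-yl]-3-(trimethylsilyl)prop-2-yn-1-ol
Conditions: Ti(OiPr)4 (15 mol %), L-(+)-diisopropyl tartrate (18 mol %), t-BuOOH (0.45 equiv), 4 Å sieves, CH2Cl2, −20 °C
Reagents that add atoms: tert-butyl hydroperoxide, CC(C)(C)OO
Why: In this Sharpless kinetic resolution with the L-(+)-tartrate, the (R)-carbinol (the spatial counterpart of the fast (S)-alkyl series, the descriptor changing only because alkynyl outranks vinyl) is epoxidised much faster and with the usual anti (erythro) preference, so stopping below half conversion fixes the carbinol centre by selection and the oxirane centre by reagent control.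

Step 4
Reactants: 7 (1S)-1-[(2R)-oxiran-2-yl]-3-(trimethylsilyl)prop-2-yn-1-ol; 2 3,5-bis(benzyloxy)phenol
Product: 8 [(3R)-3-[3,5-bis(benzyloxy)phenoxy]-3-[(2R)-oxiran-2-yl]prop-1-yn-1-yl]trimethylsilane
Conditions: PPh3, DIAD, toluene, 0 °C to rt
Reagents that add atoms: none
Why: Mitsunobu etherification displaces the activated propargylic oxygen by SN2 with inversion (anti to syn, the relation a cis-chroman needs), while the silyl cap discourages SN2' attack and the neutral medium spares the oxirane.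

Step 5
Reactants: 8 [(3R)-3-[3,5-bis(benzyloxy)phenoxy]-3-[(2R)-oxiran-2-yl]prop-1-yn-1-yl]trimethylsilane
Product: 9 (2R,3R)-5,7-bis(benzyloxy)-2-[(trimethylsilyl)ethynyl]chroman-3-ol
Conditions: Sc(OTf)3 (5 mol %), (CF3)2CHOH–CH2Cl2 1:4, 0 °C
Reagents that add atoms: none
Why: Intramolecular Friedel–Crafts alkylation of the phloroglucinol-type ring by the activated terminal epoxide (6-endo attack at CH2, known for aryl glycidyl ethers) breaks no bond at either stereocentre, the two ortho positions are equivalent, and an oxophilic rather than carbophilic Lewis acid leaves the aryl propargyl ether unit alone.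

Step 6
Reactants: 9 (2R,3R)-5,7-bis(benzyloxy)-2-[(trimethylsilyl)ethynyl]chroman-3-ol
Product: 11 (2R,3R)-3,5,7-tris(benzyloxy)-2-ethynylchroman, via silylated benzyl ether 10 (not isolated)
Conditions: NaH, BnBr, DMF, 0 °C; then MeOH, K2CO3 (cat.), rt
Reagents that add atoms: benzyl bromide, BrCc1ccccc1
Why: Williamson benzylation of the secondary alkoxide is followed in the same flask by methanolysis of the alkynyl C–Si bond, and neither operation touches C2 or C3.

Step 7
Reactants: 12 3-(3,4-dimethoxyphenyl)propanoic acid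
Product: 13 3-(2-bromo-4,5-dimethoxyphenyl)propanoic acid
Conditions: Br2, AcOH, rt
Reagents that add atoms: bromine, BrBr
Why: Electrophilic aromatic bromination goes para to the 3-methoxy group and ortho to the side chain, which blocks the position where ring closure would otherwise occur.

Step 8
Reactants: 13 3-(2-bromo-4,5-dimethoxyphenyl)propanoic acid
Product: 14 4-bromo-6,7-dimethoxyindan-1-one
Conditions: P2O5–MeSO3H (Eaton's reagent), 50 °C
Reagents that add atoms: none
Why: Intramolecular Friedel–Crafts acylation can use only the remaining ortho position next to a methoxy group, which gives the 6,7-dioxygenated 4-bromoindanone with bromine serving as blocking group and later coupling handle.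

Step 9
Reactants: 14 4-bromo-6,7-dimethoxyindan-1-one
Product: 15 4-bromo-6,7-dihydroxyindan-1-one
Conditions: BBr3, CH2Cl2, −78 °C to rt; H2O
Reagents that add atoms: none
Why: Lewis-acid ether cleavage frees the catechol at this early stage, because the methyl ethers needed to survive step 8 could not be removed at the end beside the gallate ester.

Step 10
Reactants: 15 4-bromo-6,7-dihydroxyindan-1-one
Product: 16 6,7-bis(benzyloxy)-4-bromoindan-1-one
Conditions: BnBr, K2CO3, DMF, 60 °C
Reagents that add atoms: benzyl bromide, BrCc1ccccc1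
Why: Williamson etherification of both phenols with a base too weak to alkylate the ketone at carbon.

Step 11
Reactants: 17 prop-2-yn-1-ol
Product: 18 (E)-3-(tributylstannyl)prop-2-en-1-ol
Conditions: Bu3SnH, AIBN (cat.), neat, 80 °C; chromatography
Reagents that add atoms: tributyltin hydride, CCCC[SnH](CCCC)CCCC
Why: Radical hydrostannation of the terminal alkyne under equilibrating conditions favours the (E)-β-stannyl allylic alcohol, and the minor isomers are removed by chromatography.

Step 12
Reactants: 16 6,7-bis(benzyloxy)-4-bromoindan-1-one; 18 (E)-3-(tributylstannyl)prop-2-en-1-ol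
Product: 19 6,7-bis(benzyloxy)-4-[(E)-3-hydroxyprop-1-enyl]indan-1-one
Conditions: Pd(PPh3)4 (5 mol %), toluene, 100 °C
Reagents that add atoms: none
Why: Stille coupling transfers the alkenyl group with retention of E geometry and tolerates the free alcohol and the ketone, so no reduction step or ketone protection is needed.

Step 13
Reactants: 19 6,7-bis(benzyloxy)-4-[(E)-3-hydroxyprop-1-enyl]indan-1-one
Product: 20 6,7-bis(benzyloxy)-4-[(2S,3S)-3-(hydroxymethyl)oxiran-2-yl]indan-1-one
Conditions: Ti(OiPr)4 (10 mol %), L-(+)-diethyl tartrate (12 mol %), t-BuOOH, 4 Å sieves, CH2Cl2, −20 °C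
Reagents that add atoms: tert-butyl hydroperoxide, CC(C)(C)OO
Why: In the Sharpless asymmetric epoxidation the L-(+)-tartrate turns an E-allylic alcohol into the (2S,3S)-epoxy alcohol and so sets both future centres of chroman G, while the ketone ortho to the 7-benzyloxy group damps the para donor that would otherwise make the aryl oxirane labile.

Step 14
Reactants: 20 6,7-bis(benzyloxy)-4-[(2S,3S)-3-(hydroxymethyl)oxiran-2-yl]indan-1-one; 2 3,5-bis(benzyloxy)phenol
Product: 21 6,7-bis(benzyloxy)-4-{(1R,2S)-1-[3,5-bis(benzyloxy)phenoxy]-2,3-dihydroxypropyl}indan-1-one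
Conditions: 2 (1.5 equiv), NaOH (1.2 equiv), H2O–1,4-dioxane, 70 °C
Reagents that add atoms: none
Why: Phenoxide opens the 3-aryl-2,3-epoxy alcohol at the benzylic carbon by SN2 with inversion (a known phenolysis of aryl glycidols), and because all the base is present as phenoxide the indanone is not enolised.

Step 15
Reactants: 21 6,7-bis(benzyloxy)-4-{(1R,2S)-1-[3,5-bis(benzyloxy)phenoxy]-2,3-dihydroxypropyl}indan-1-one
Product: 23 (2S,3R)-3-[6,7-bis(benzyloxy)-1-oxoindan-4-yl]-3-[3,5-bis(benzyloxy)phenoxy]-2-(methylsulfonyloxy)propyl acetate, via primary monoacetate 22 (not isolated)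
Conditions: AcCl, 2,4,6-collidine, CH2Cl2, −78 °C; then MsCl, Et3N, 0 °C
Reagents that add atoms: acetyl chloride, CC(=O)Cl; methanesulfonyl chloride, CS(=O)(=O)Cl
Why: Low-temperature acetylation with a hindered pyridine base picks the primary hydroxyl, and the remaining secondary one is mesylated in the same flask, which prepares inversion at the carbinol carbon.

Step 16
Reactants: 23 (2S,3R)-3-[6,7-bis(benzyloxy)-1-oxoindan-4-yl]-3-[3,5-bis(benzyloxy)phenoxy]-2-(methylsulfonyloxy)propyl acetate
Product: 25 6,7-bis(benzyloxy)-4-{(R)-[3,5-bis(benzyloxy)phenoxy][(2R)-oxiran-2-yl]methyl}indan-1-one, via hydroxy mesylate 24 (not isolated)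
Conditions: K2CO3, MeOH–THF, 0 °C to rt
Reagents that add atoms: none
Why: Methanolysis of the acetate releases the primary alkoxide, which displaces the neighbouring mesylate (3-exo-tet SN2) with inversion and so turns the anti into the syn aryloxy epoxide that corresponds to a cis-chroman.

Step 17
Reactants: 25 6,7-bis(benzyloxy)-4-{(R)-[3,5-bis(benzyloxy)phenoxy][(2R)-oxiran-2-yl]methyl}indan-1-one
Product: 26 6,7-bis(benzyloxy)-4-[(2R,3R)-5,7-bis(benzyloxy)-3-hydroxychroman-2-yl]indan-1-one
Conditions: AuCl3 (5 mol %), AgOTf (15 mol %), ClCH2CH2Cl, 40 °C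
Reagents that add atoms: none
Why: Gold-catalysed cycloalkylation of an electron-rich arene by a tethered terminal epoxide (a 6-endo Friedel–Crafts closure known for aryl glycidyl ethers and flavan-3-ol skeletons) forms C4–C4a without breaking a bond at either stereocentre, so the syn relation becomes the 2,3-cis chroman.

Step 18
Reactants: 26 6,7-bis(benzyloxy)-4-[(2R,3R)-5,7-bis(benzyloxy)-3-hydroxychroman-2-yl]indan-1-one; 27 3,4,5-tris(benzyloxy)benzoic acid
Product: 28 (2R,3R)-5,7-bis(benzyloxy)-2-[6,7-bis(benzyloxy)-1-oxoindan-4-yl]chroman-3-yl 3,4,5-tris(benzyloxy)benzoate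
Conditions: DCC, DMAP, CH2Cl2, rt
Reagents that add atoms: none
Why: Steglich esterification acylates the axial 3-hydroxyl at oxygen, so C3 keeps its configuration.

Step 19
Reactants: 28 (2R,3R)-5,7-bis(benzyloxy)-2-[6,7-bis(benzyloxy)-1-oxoindan-4-yl]chroman-3-yl 3,4,5-tris(benzyloxy)benzoate
Product: 30 (2R,3R)-5,7-bis(benzyloxy)-2-[6,7-bis(benzyloxy)-2-hydroxy-1-oxoindan-4-yl]chroman-3-yl 3,4,5-tris(benzyloxy)benzoate (both indanone C2 epimers), via sodium enolate 29 (not isolated)
Conditions: NaN(SiMe3)2 (1.05 equiv), THF, −78 °C; 2-(phenylsulfonyl)-3-phenyloxaziridine; AcOH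
Reagents that add atoms: 2-(phenylsulfonyl)-3-phenyloxaziridine, O=S(=O)(c1ccccc1)N1OC1c1ccccc1
Why: In this Davis enolate hydroxylation only C2 can be enolised and the ketone is by far the most acidic site, and the new centre forms as an inconsequential mixture because it is oxidised away in step 20.

Step 20
Reactants: 30 (2R,3R)-5,7-bis(benzyloxy)-2-[6,7-bis(benzyloxy)-2-hydroxy-1-oxoindan-4-yl]chroman-3-yl 3,4,5-tris(benzyloxy)benzoate
Product: 31 (2R,3R)-5,7-bis(benzyloxy)-2-[6,7-bis(benzyloxy)-1,2-dioxoindan-4-yl]chroman-3-yl 3,4,5-tris(benzyloxy)benzoate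
Conditions: Dess–Martin periodinane, CH2Cl2, 0 °C to rt
Reagents that add atoms: none
Why: Dess–Martin oxidation takes the α-ketol to the 1,2-diketone under neutral conditions that leave the benzyl ethers, the ester and the electron-rich rings alone.

Step 21
Reactants: 31 (2R,3R)-5,7-bis(benzyloxy)-2-[6,7-bis(benzyloxy)-1,2-dioxoindan-4-yl]chroman-3-yl 3,4,5-tris(benzyloxy)benzoate
Product: 32 (2R,3R)-5,7-bis(benzyloxy)-2-[6,7-bis(benzyloxy)-2-(tert-butyldimethylsilyloxy)-1-oxo-1H-inden-4-yl]chroman-3-yl 3,4,5-tris(benzyloxy)benzoate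
Conditions: TBSOTf, Et3N, CH2Cl2, −78 to 0 °C, dark; used at once
Reagents that add atoms: tert-butyldimethylsilyl triflate, CC(C)(C)[Si](C)(C)OS(=O)(=O)C(F)(F)F
Why: In this soft enolisation the silyl triflate activates the non-conjugated C2 carbonyl and the amine removes a benzylic C3 proton, which gives O-silylation only (as with cyclic 1,2-diketones in general) and thus the 2-siloxyindenone without a dehydrogenation step.

Step 22
Reactants: 32 (2R,3R)-5,7-bis(benzyloxy)-2-[6,7-bis(benzyloxy)-2-(tert-butyldimethylsilyloxy)-1-oxo-1H-inden-4-yl]chroman-3-yl 3,4,5-tris(benzyloxy)benzoate; 11 (2R,3R)-3,5,7-tris(benzyloxy)-2-ethynylchroman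
Product: 33 cis-fused 2a,7a-dihydro-7H-cyclobuta[a]inden-7-one photoadduct (both facial isomers; one drawn)
Conditions: hν (420 nm LED), 11 (3 equiv, excess recovered), 32 added by syringe pump, CH2Cl2, −20 °C, Ar
Reagents that add atoms: none
Why: Only 32 absorbs at 420 nm, and intersystem crossing gives its ππ* triplet, which adds to the alkyne stepwise: the CH terminus C7 bonds to C6, leaving a benzylic radical at C9 and a vinyl radical at C8, and after spin inversion these recombine to form C8–C9. The closest known reaction type is the [2+2] photocycloaddition of cyclopentenones and other cyclic enones with terminal alkynes to give bicyclo[3.2.0]hept-6-en-2-ones. The cyclobutene is closed by radical recombination within the 1,4-biradical, and the five-membered ring allows only cis fusion, which fixes the relative configuration of the new centres C6 and C9. Which face of the indenone is attacked is left to the weak bias of chroman G and does not matter, since both centres become sp2 in step 23. The step needs head-to-tail orientation and cross-addition rather than indenone dimerisation: C6 becomes quaternary and carries the bulky silyl ether, so only the unsubstituted alkyne carbon should bond there, and this group together with the peri chroman G, the low stationary concentration of 32 and the excess of 11 holds back dimerisation. The adduct is an aryl ketone transparent at 420 nm, so a secondary 1,3-acyl shift of the β,γ-unsaturated ketone is avoided.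

Step 23
Reactants: 33 cis-fused 2a,7a-dihydro-7H-cyclobuta[a]inden-7-one photoadduct
Product: 35 deca-O-benzyl theaflavin gallate bearing a free 6-OH, via silyl tropolone ether 34 (not isolated)
Conditions: xylenes, BHT (cat.), 140 °C, Ar; then 0 °C, Bu4NF, AcOH, THF
Reagents that add atoms: none
Why: This is the thermal opening of a bicyclo[3.2.0]heptadienone to a tropone, in which the C6–C9 bond is a cyclobutene σ-bond that is also benzylic, α to the ketone and α to oxygen, so its cleavage (through a stabilised diradicaloid path, since cis fusion excludes conrotation) should set in near this temperature, both facial isomers converge as C6 and C9 become sp2, and buffered fluoride then removes the labile tropolone silyl ether without touching the gallate.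

Step 24
Reactants: 35 deca-O-benzyl theaflavin gallate bearing a free 6-OH
Product: 36 theaflavin-3-gallate (target)
Conditions: H2 (1 atm), Pd(OH)2/C, THF–MeOH, rt
Reagents that add atoms: none
Why: Hydrogenolysis of the ten benzyl ethers under conditions established for benzylated flavan-3-ol gallates should leave the ester, the benzylic C2–O bonds of both chromans and the tropolone ring intact if stopped at full debenzylation.

## Compound list

1 | phloroglucinol | Oc1cc(O)cc(O)c1 | starting material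
2 | 3,5-bis(benzyloxy)phenol | Oc1cc(OCc2ccccc2)cc(OCc2ccccc2)c1 | intermediate
3 | trimethylsilylacetylene | C#C[Si](C)(C)C | starting material
4 | acrolein | C=CC=O | starting material
5 | lithium trimethylsilylacetylide | [Li]C#C[Si](C)(C)C | intermediate
6 | rac-5-(trimethylsilyl)pent-1-en-4-yn-3-ol | C[Si](C)(C)C#CC(O)C=C | intermediate
7 | (1S)-1-[(2R)-oxiran-2-yl]-3-(trimethylsilyl)prop-2-yn-1-ol (anti) | C[Si](C)(C)C#C[C@H](O)[C@H]1CO1 | intermediate
8 | [(3R)-3-[3,5-bis(benzyloxy)phenoxy]-3-[(2R)-oxiran-2-yl]prop-1-yn-1-yl]trimethylsilane (syn) | C[Si](C)(C)C#C[C@@H](Oc1cc(OCc2ccccc2)cc(OCc2ccccc2)c1)[C@H]1CO1 | intermediate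
9 | (2R,3R)-5,7-bis(benzyloxy)-2-[(trimethylsilyl)ethynyl]chroman-3-ol (cis) | C[Si](C)(C)C#C[C@H]1Oc2cc(OCc3ccccc3)cc(OCc3ccccc3)c2C[C@H]1O | intermediate
10 | (2R,3R)-3,5,7-tris(benzyloxy)-2-[(trimethylsilyl)ethynyl]chroman | C[Si](C)(C)C#C[C@H]1Oc2cc(OCc3ccccc3)cc(OCc3ccccc3)c2C[C@H]1OCc1ccccc1 | intermediate
11 | (2R,3R)-3,5,7-tris(benzyloxy)-2-ethynylchroman (future chroman F) | C#C[C@H]1Oc2cc(OCc3ccccc3)cc(OCc3ccccc3)c2C[C@H]1OCc1ccccc1 | intermediate
12 | 3-(3,4-dimethoxyphenyl)propanoic acid | COc1ccc(CCC(=O)O)cc1OC | starting material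
13 | 3-(2-bromo-4,5-dimethoxyphenyl)propanoic acid | COc1cc(Br)c(CCC(=O)O)cc1OC | intermediate
14 | 4-bromo-6,7-dimethoxyindan-1-one | COc1cc(Br)c2CCC(=O)c2c1OC | intermediate
15 | 4-bromo-6,7-dihydroxyindan-1-one | Oc1cc(Br)c2CCC(=O)c2c1O | intermediate
16 | 6,7-bis(benzyloxy)-4-bromoindan-1-one | O=C1CCc2c(Br)cc(OCc3ccccc3)c(OCc3ccccc3)c21 | intermediate
17 | prop-2-yn-1-ol | C#CCO | starting material
18 | (E)-3-(tributylstannyl)prop-2-en-1-ol | CCCC[Sn](CCCC)(CCCC)/C=C/CO | intermediate
19 | 6,7-bis(benzyloxy)-4-[(E)-3-hydroxyprop-1-enyl]indan-1-one | O=C1CCc2c(/C=C/CO)cc(OCc3ccccc3)c(OCc3ccccc3)c21 | intermediate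
20 | 6,7-bis(benzyloxy)-4-[(2S,3S)-3-(hydroxymethyl)oxiran-2-yl]indan-1-one | O=C1CCc2c([C@@H]3O[C@H]3CO)cc(OCc4ccccc4)c(OCc4ccccc4)c21 | intermediate
21 | 6,7-bis(benzyloxy)-4-{(1R,2S)-1-[3,5-bis(benzyloxy)phenoxy]-2,3-dihydroxypropyl}indan-1-one (anti) | O=C1CCc2c([C@@H](Oc3cc(OCc4ccccc4)cc(OCc4ccccc4)c3)[C@@H](O)CO)cc(OCc4ccccc4)c(OCc4ccccc4)c21 | intermediate
22 | primary monoacetate of 21, (2S,3R)-configured propyl chain | O=C1CCc2c([C@@H](Oc3cc(OCc4ccccc4)cc(OCc4ccccc4)c3)[C@@H](O)COC(C)=O)cc(OCc4ccccc4)c(OCc4ccccc4)c21 | intermediate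
23 | (2S,3R)-3-[6,7-bis(benzyloxy)-1-oxoindan-4-yl]-3-[3,5-bis(benzyloxy)phenoxy]-2-(methylsulfonyloxy)propyl acetate | O=C1CCc2c([C@@H](Oc3cc(OCc4ccccc4)cc(OCc4ccccc4)c3)[C@@H](OS(C)(=O)=O)COC(C)=O)cc(OCc4ccccc4)c(OCc4ccccc4)c21 | intermediate
24 | hydroxy mesylate (23 without the acetyl group) | O=C1CCc2c([C@@H](Oc3cc(OCc4ccccc4)cc(OCc4ccccc4)c3)[C@@H](OS(C)(=O)=O)CO)cc(OCc4ccccc4)c(OCc4ccccc4)c21 | intermediate
25 | 6,7-bis(benzyloxy)-4-{(R)-[3,5-bis(benzyloxy)phenoxy][(2R)-oxiran-2-yl]methyl}indan-1-one (syn) | O=C1CCc2c([C@@H](Oc3cc(OCc4ccccc4)cc(OCc4ccccc4)c3)[C@H]3CO3)cc(OCc4ccccc4)c(OCc4ccccc4)c21 | intermediate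
26 | 6,7-bis(benzyloxy)-4-[(2R,3R)-5,7-bis(benzyloxy)-3-hydroxychroman-2-yl]indan-1-one (cis) | O=C1CCc2c([C@H]3Oc4cc(OCc5ccccc5)cc(OCc5ccccc5)c4C[C@H]3O)cc(OCc5ccccc5)c(OCc5ccccc5)c21 | intermediate
27 | 3,4,5-tris(benzyloxy)benzoic acid | O=C(O)c1cc(OCc2ccccc2)c(OCc2ccccc2)c(OCc2ccccc2)c1 | starting material
28 | (2R,3R)-5,7-bis(benzyloxy)-2-[6,7-bis(benzyloxy)-1-oxoindan-4-yl]chroman-3-yl 3,4,5-tris(benzyloxy)benzoate | O=C1CCc2c([C@H]3Oc4cc(OCc6ccccc6)cc(OCc6ccccc6)c4C[C@H]3OC(=O)c5cc(OCc6ccccc6)c(OCc6ccccc6)c(OCc6ccccc6)c5)cc(OCc6ccccc6)c(OCc6ccccc6)c21 | intermediate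
29 | sodium C1–C2 enolate of 28 | [Na+].[O-]C1=CCc2c([C@H]3Oc4cc(OCc6ccccc6)cc(OCc6ccccc6)c4C[C@H]3OC(=O)c5cc(OCc6ccccc6)c(OCc6ccccc6)c(OCc6ccccc6)c5)cc(OCc6ccccc6)c(OCc6ccccc6)c21 | intermediate
30 | 2-hydroxyindanone gallate (28 with OH on indanone C2, both epimers) | O=C1C(O)Cc2c([C@H]3Oc4cc(OCc6ccccc6)cc(OCc6ccccc6)c4C[C@H]3OC(=O)c5cc(OCc6ccccc6)c(OCc6ccccc6)c(OCc6ccccc6)c5)cc(OCc6ccccc6)c(OCc6ccccc6)c21 | intermediate
31 | indane-1,2-dione gallate | O=C1C(=O)Cc2c([C@H]3Oc4cc(OCc6ccccc6)cc(OCc6ccccc6)c4C[C@H]3OC(=O)c5cc(OCc6ccccc6)c(OCc6ccccc6)c(OCc6ccccc6)c5)cc(OCc6ccccc6)c(OCc6ccccc6)c21 | intermediate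
32 | 2-(tert-butyldimethylsilyloxy)inden-1-one bearing perbenzylated chroman G gallate on C4 and benzyloxy on C6 and C7 | O=C1C(O[Si](C)(C)C(C)(C)C)=Cc2c([C@H]3Oc4cc(OCc6ccccc6)cc(OCc6ccccc6)c4C[C@H]3OC(=O)c5cc(OCc6ccccc6)c(OCc6ccccc6)c(OCc6ccccc6)c5)cc(OCc6ccccc6)c(OCc6ccccc6)c21 | intermediate
33 | cis-fused 5,6-bis(benzyloxy)-7a-(tert-butyldimethylsilyloxy)-2-(chroman F)-3-(chroman G gallate)-2a,7a-dihydro-7H-cyclobuta[a]inden-7-one (C7a = core C6, C1 = C7, C2 = C8, C2a = C9; one facial isomer drawn, the other has both new centres inverted) | O=C1[C@]7(O[Si](C)(C)C(C)(C)C)C=C([C@H]3Oc4cc(OCc6ccccc6)cc(OCc6ccccc6)c4C[C@H]3OCc6ccccc6)[C@@H]7c2c([C@H]3Oc4cc(OCc6ccccc6)cc(OCc6ccccc6)c4C[C@H]3OC(=O)c5cc(OCc6ccccc6)c(OCc6ccccc6)c(OCc6ccccc6)c5)cc(OCc6ccccc6)c(OCc6ccccc6)c21 | intermediate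
34 | 6-O-(tert-butyldimethylsilyl) deca-O-benzyl theaflavin gallate | O=C(O[C@@H]1Cc2c(OCc6ccccc6)cc(OCc6ccccc6)cc2O[C@@H]1c1cc(OCc6ccccc6)c(OCc6ccccc6)c2c(=O)c(O[Si](C)(C)C(C)(C)C)cc([C@H]3Oc4cc(OCc6ccccc6)cc(OCc6ccccc6)c4C[C@H]3OCc6ccccc6)cc12)c1cc(OCc6ccccc6)c(OCc6ccccc6)c(OCc6ccccc6)c1 | intermediate
35 | deca-O-benzyl theaflavin gallate with free 6-OH | O=C(O[C@@H]1Cc2c(OCc6ccccc6)cc(OCc6ccccc6)cc2O[C@@H]1c1cc(OCc6ccccc6)c(OCc6ccccc6)c2c(=O)c(O)cc([C@H]3Oc4cc(OCc6ccccc6)cc(OCc6ccccc6)c4C[C@H]3OCc6ccccc6)cc12)c1cc(OCc6ccccc6)c(OCc6ccccc6)c(OCc6ccccc6)c1 | intermediate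
36 | theaflavin-3-gallate | O=C(O[C@@H]1Cc2c(O)cc(O)cc2O[C@@H]1c1cc(O)c(O)c2c(=O)c(O)cc([C@H]3Oc4cc(O)cc(O)c4C[C@H]3O)cc12)c1cc(O)c(O)c(O)c1 | target

## Step count and risks

Total steps: 24. Longest linear sequence: 17 steps (12 to 36, steps 7–10 and 12–24).

**Step 22.** The excited indenone may be lost before it meets a hindered, unactivated alkyne. The competing processes are self-dimerisation, electron-transfer quenching by the electron-rich chroman rings, and hydrogen abstraction from the 7-benzyloxy group. The biradical may also close in the head-to-head sense.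

Fallback: the cycloaddition is made intramolecular through a disiloxane tether from O6 to the alkyne terminus C7. It sets out from 11 and 31.
- n-BuLi (THF, −78 °C) converts 11 into its lithium acetylide F1. Adding this to excess 1,3-dichloro-1,1,3,3-tetraisopropyldisiloxane gives the alkynyl chlorodisiloxane F2.
- AgOTf turns F2 in the flask into the silyl triflate F3. With Et3N this silylates the enol of 31 as in step 21 and gives the tethered siloxyindenone F4.
- Irradiation at 420 nm in high dilution closes the cyclobutene in the straight mode. The six-membered ring C6–O–Si–O–Si–C7 can form only if C7 bonds to C6, which leaves C8 for C9. The product is the bridged photoadduct F5.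
- Excess Bu4NF in wet THF cleaves the O6–Si bond, the freed alkoxide breaks C6–C9, and the C7–Si bond of the electron-rich tropolonate is protodesilylated. The sequence rejoins the route at 35.

**Step 23.** Because the cis ring fusion excludes the conrotatory path, the opening may need temperatures at which other processes take over. These are loss of benzyl groups, elimination of the gallate, and acyl shifts of the β,γ-unsaturated ketone.

Fallback: the neutral thermolysis is replaced by an anionic fragmentation. It sets out from 33.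
- Bu4NF buffered with AcOH (THF, −20 °C) frees the tertiary α-ketol F6.
- DBU (THF, 0 °C) converts F6 into the C6 alkoxide, which expels C9 as a carbanion stabilised by the ortho-acyl arene and by C7=C8. This is a retro-aldol cleavage of a cyclobutanol, as in the second stage of the de Mayo reaction.
- Protonation of the tropolonate gives 35.

**Step 21.** The diketone may condense with itself under amine base. The C3 protons lie under the peri chroman G and may be removed slowly. The indenone may dimerise on concentration.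

Fallback: the diketone is bypassed and the double bond is introduced by dehydrogenation. It sets out from 30.
- TBSOTf and 2,6-lutidine give the 2-siloxyindanone F7 (C2 epimers).
- LiN(SiMe3)2 (THF, −78 °C) gives its lithium enolate F8, which is treated with N-tert-butylbenzenesulfinimidoyl chloride (Mukaiyama dehydrogenation).
- The syn elimination can take only a C3 hydrogen and gives 32.

## Further compounds

F1 | step 22 | lithium acetylide of 11 | [Li]C#C[C@H]1Oc2cc(OCc3ccccc3)cc(OCc3ccccc3)c2C[C@H]1OCc1ccccc1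
F2 | step 22 | (2R,3R)-3,5,7-tris(benzyloxy)-2-[(3-chloro-1,1,3,3-tetraisopropyldisiloxanyl)ethynyl]chroman | CC(C)[Si](Cl)(C(C)C)O[Si](C(C)C)(C(C)C)C#C[C@H]1Oc2cc(OCc3ccccc3)cc(OCc3ccccc3)c2C[C@H]1OCc1ccccc1
F3 | step 22 | silyl triflate corresponding to F2 | CC(C)[Si](OS(=O)(=O)C(F)(F)F)(C(C)C)O[Si](C(C)C)(C(C)C)C#C[C@H]1Oc2cc(OCc3ccccc3)cc(OCc3ccccc3)c2C[C@H]1OCc1ccccc1
F4 | step 22 | 2-siloxyindenone tethered through O6–Si(iPr)2–O–Si(iPr)2 to the alkyne terminus of chroman F | O=C1C(O[Si](C(C)C)(C(C)C)O[Si](C(C)C)(C(C)C)C#C[C@H]7Oc8cc(OCc6ccccc6)cc(OCc6ccccc6)c8C[C@H]7OCc6ccccc6)=Cc2c([C@H]3Oc4cc(OCc6ccccc6)cc(OCc6ccccc6)c4C[C@H]3OC(=O)c5cc(OCc6ccccc6)c(OCc6ccccc6)c(OCc6ccccc6)c5)cc(OCc6ccccc6)c(OCc6ccccc6)c21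
F5 | step 22 | cis-fused cyclobuta[a]indenone with a 1,3-dioxa-2,4-disilacyclohexane ring spanning O6 and C7 (one facial isomer drawn) | O=C1[C@@]79O[Si](C(C)C)(C(C)C)O[Si](C(C)C)(C(C)C)C9=C([C@H]3Oc4cc(OCc6ccccc6)cc(OCc6ccccc6)c4C[C@H]3OCc6ccccc6)[C@@H]7c2c([C@H]3Oc4cc(OCc6ccccc6)cc(OCc6ccccc6)c4C[C@H]3OC(=O)c5cc(OCc6ccccc6)c(OCc6ccccc6)c(OCc6ccccc6)c5)cc(OCc6ccccc6)c(OCc6ccccc6)c21
F6 | step 23 | tertiary α-ketol (33 with free hydroxyl on core C6; one facial isomer drawn) | O=C1[C@]7(O)C=C([C@H]3Oc4cc(OCc6ccccc6)cc(OCc6ccccc6)c4C[C@H]3OCc6ccccc6)[C@@H]7c2c([C@H]3Oc4cc(OCc6ccccc6)cc(OCc6ccccc6)c4C[C@H]3OC(=O)c5cc(OCc6ccccc6)c(OCc6ccccc6)c(OCc6ccccc6)c5)cc(OCc6ccccc6)c(OCc6ccccc6)c21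
F7 | step 21 | 2-(tert-butyldimethylsilyloxy)indan-1-one gallate (silyl ether of 30, both C2 epimers) | O=C1C(O[Si](C)(C)C(C)(C)C)Cc2c([C@H]3Oc4cc(OCc6ccccc6)cc(OCc6ccccc6)c4C[C@H]3OC(=O)c5cc(OCc6ccccc6)c(OCc6ccccc6)c(OCc6ccccc6)c5)cc(OCc6ccccc6)c(OCc6ccccc6)c21
F8 | step 21 | lithium enolate of F7 | [Li+].[O-]C1=C(O[Si](C)(C)C(C)(C)C)Cc2c([C@H]3Oc4cc(OCc6ccccc6)cc(OCc6ccccc6)c4C[C@H]3OC(=O)c5cc(OCc6ccccc6)c(OCc6ccccc6)c(OCc6ccccc6)c5)cc(OCc6ccccc6)c(OCc6ccccc6)c21
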